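Compound numbers used below are those of the steps and of the compound list.

## Analysis of the target

Selaginellin A, compound 19, is built on a 1,2,3,4-tetrasubstituted benzene, ring A. C1 carries a methyl group, C2 an ethynyl group that ends in the 4-hydroxyphenyl ring E, C3 the exocyclic carbon C7, and C4 the 4-hydroxyphenyl ring B; C5 and C6 carry hydrogen. C7 is sp2: it bears the phenyl ring C and is doubly bonded to ring D, a cyclohexa-2,5-dien-1-one, so that C7 and ring D form a para-quinone methide. There is no stereogenic centre, and the C7=C bond has no E/Z isomerism because ring D is symmetrical; hindered rotation about C3–C7 is not specified and is not addressed. The sensitive groups are the quinone methide (electrophilic at C7, easily reduced), the two free phenols, and the diarylalkyne ortho to C7, which can cyclise onto a cationic C7 under acid. The difficulty is the crowding: C3 sits between the alkynyl-bearing C2 and the aryl-bearing C4 and must itself carry a fully substituted carbon, so forming C3–C7 on a finished arene would mean reacting at a di-ortho-substituted position. The route rests on the fact that C3 lies between two ring carbons that each bear a carbon substituent, just as C2 of cyclohexane-1,3-dione 3 lies between two carbonyl carbons that can each accept a carbon nucleophile. Ring A is therefore mapped onto 3: the dione C2 becomes C3, the two carbonyls become C2 and C4, and the three methylenes become C1, C6 and C5.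

## Retrosynthetic reasoning

19 to 18. The C7=ring D double bond and the ring D carbonyl are traced back to a C7–H bond and a 4-hydroxyphenyl group, so 19 is the two-electron oxidation product of triphenol 18. The quinone methide is removed first because it would not survive organometallic reagents. C7 can then be an ordinary sp3 diarylmethine throughout, and its configuration is irrelevant. The forward step must take hydride from C7 and leave the two other phenols alone.

18 to 17. The three phenolic O–H bonds are traced to O–CH3 bonds. Methyl ethers are chosen because they tolerate the acid of the key step, strong bases, organolithium and organocerium reagents, and the quinone oxidant used for aromatisation. The forward step must cleave three aryl methyl ethers without adding across the alkyne.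

17 to 16 to 15. Ring A is dearomatised: 17 comes from cyclohexadiene 16 by loss of two hydrogens, and 16 from tertiary carbinol 15 by dehydration. This turns C4 into a former carbonyl carbon, so that the crowding is built up on a non-planar six-membered ring and not on a flat arene.

15 to 11 plus 12. The C4–ring B bond is cut to give enone 11 and an aryl nucleophile made from 12 through 13 and 14. The cut is placed here because C4 is the carbonyl carbon of 11; a cross-coupling on the arene would need a leaving group next to the crowded C3. The forward addition must go 1,2 and must outrun enolisation and conjugate addition.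

11 to 7 plus 8. The bond from C2 to the alkyne is cut to give vinylogous ester 7 and acetylide 9, made from 8. Acetylide addition to the ketone carbonyl of 7 gives 10, and hydrolysis of 10 moves the carbonyl to the former enol ether carbon, the future C4. The alkyne is thus attached by carbonyl addition, with no coupling at a hindered aryl position, and the transposition exposes the next electrophilic site.

7 to 5. The C1–CH3 bond is cut to give enolate 6, formed from 5 at the carbon alpha-prime to the ketone. Placing the methyl next to the carbonyl that will become C2 fixes the order methyl, alkynyl, C7, aryl around the ring.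

5 to 4. The enol ether O–CH3 bond is cut. Because the two carbonyls of 4 are equivalent, it does not matter which oxygen is methylated.

4 to 2 plus 3. The C3–C7 bond, the most congested bond of 19, is cut between the dione C2 and the benzhydryl carbon. It is formed first, on a saturated ring with no ortho substituents, by trapping the cation from 2 with the enol of 3. The forward step must alkylate at carbon, not oxygen, and only once.

2 to 1. The C7–H bond is traced to the carbonyl of commercial ketone 1 by hydride reduction.

## Alternatives that were turned down

Alternative 1: Ring A is cut at C1–C2 and C3–C4 into two pieces, the diene (1E,3E)-1-(4-methoxyphenyl)penta-1,3-diene A2 and the diynone 5-(4-methoxyphenyl)-1-phenylpenta-2,4-diyn-1-one A3.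
- Forward key step: a thermal Diels–Alder reaction of diene A2 across the ketone-activated triple bond of diynone A3 would give the cis-cyclohexa-1,4-diene A1. Dehydrogenation, addition of an anisyl-metal reagent from 12 to the ketone, and Lewis-acid demethylation would then lead to 19.
- For it: all four substituents of ring A are set in one convergent step, and C7 enters as a ketone, so no separate final oxidation is needed. On convergence and probably on step count it is stronger than the chosen route.
- Against it: both termini of diene A2 are substituted, so regiochemistry rests only on the anisyl terminus directing more strongly than the methyl terminus, and a regioisomer with methyl and aryl exchanged is expected alongside A1.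
- Against it: A3 is a doubly unsaturated Michael acceptor that may polymerise or react at its second triple bond at the temperature that a 1,4-disubstituted diene such as A2 requires.
- Against it: the aryl addition that completes C7 takes place on a ketone flanked by two ortho substituents.
- Comparison: the chosen strategy is longer and linear, but each substituent of ring A is placed by carbonyl chemistry with no regiochemical ambiguity, and the crowded C3–C7 bond is made before any neighbour exists.

Alternative 2: The bond from the outer alkyne carbon to ring E is traced, together with the triple bond, to the vinyl bromide (Z)-2-bromo-3-[2-bromo-1-(4-methoxyphenyl)ethenyl]-4'-methoxy-4-methyl-1,1'-biphenyl A5, in which the anisyl group sits on the inner alkene carbon.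
- Forward key step: a lithium amide base would remove the vinylic hydrogen of A5 to give a bromo-lithio carbenoid, and a Fritsch–Buttenberg–Wiechell 1,2-shift of the anisyl group with loss of bromide would give alkyne A4. Bromine–lithium exchange at C3 of A4, addition to ketone 1 and demethylation would finish the synthesis.
- For it: the hindered alkyne arises by a unimolecular rearrangement that is indifferent to ortho crowding. On this point it is stronger than the chosen route, which relies on adding an acetylide to a shielded carbonyl.
- Against it: A5 requires a 1,1-diarylalkene on an aryl ring with two ortho substituents, made from a hindered diaryl ketone, so the steric problem is moved, not removed.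
- Against it: the strong base meets the aryl bromide of A5, which invites competing halogen–metal exchange.
- Against it: the C3–C7 bond is made last, by a di-ortho-flanked aryllithium from A4 attacking a benzophenone, which is the most demanding bond formation at the most crowded site.
- Comparison: the step count would not be lower than nine. The chosen strategy makes C3–C7 first at an unhindered sp3 carbon.

Alternative 3: The C3–C7 bond and the bond from C2 to the alkyne are cut together, leading to the aryl iodide 4-chloro-2-iodotoluene A7, benzoic anhydride A8 and alkyne 8.
- Forward key step: a Catellani relay under palladium catalysis with a strained bicyclic alkene as transient mediator would acylate the C3–H bond of iodide A7 with anhydride A8 and then couple C2 with 8, giving ketone A6. Suzuki coupling at the chloride of A6, anisyl addition to the ketone and demethylation would follow.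
- For it: three components join in one step and the whole synthesis would take about four steps. On step economy it is clearly stronger than the chosen nine-step route.
- Against it: the C–H bond of A7 to be acylated lies between the iodine-bearing carbon and the chlorine-bearing C4, and palladacycle formation at a doubly flanked position runs against the steric preference of this relay.
- Against it: A8 and the terminal alkyne 8 together can couple directly to an ynone, and the alkyne can couple at C2 of A7 before the relay has acted.
- Against it: a late aryl addition to the hindered ketone of A6 is again needed.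
- Comparison: the chosen strategy pays five more steps, but each bond is made by an established reaction at a site without that steric penalty, so the risk is spread and not staked on one step.

Key step: step 2

Remark on the chemistry: every chiral intermediate is racemic. A compound with one stereocentre is drawn as one enantiomer and a mixture of diastereomers is drawn without descriptors, since all these centres are erased before 19.

## Route

Step 1
Reactants: 1 4-methoxybenzophenone
Product: 2 (4-methoxyphenyl)(phenyl)methanol (racemic)
Conditions: NaBH4, MeOH, 0 °C to rt
Reagents that add atoms: none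
Why: Hydride reduction of a diaryl ketone by NaBH4 is fast and clean; the carbinol centre is racemic, which does not matter because it is ionised in step 2.

Step 2
Reactants: 2 (4-methoxyphenyl)(phenyl)methanol; 3 cyclohexane-1,3-dione (1.5 equiv)
Product: 4 2-[(4-methoxyphenyl)(phenyl)methyl]cyclohexane-1,3-dione (racemic)
Conditions: TsOH·H2O (10 mol%), MeNO2, 60 °C
Reagents that add atoms: none
Why: TsOH protonates the hydroxyl of 2 and loss of water gives a diarylmethyl cation stabilised by the para-methoxy group; the enol of 3 attacks it through C2 in an SN1 alkylation that forms the future C3–C7 bond, and proton loss returns the catalyst. The closest known reaction type is the Brønsted- or Lewis-acid-catalysed direct benzylation of 1,3-dicarbonyl compounds, cyclic 1,3-diones included, with benzhydrols. No ring is closed. The new stereocentre at C7 comes from a planar cation with no controlling element and is racemic, which is acceptable because C7 becomes sp2 in step 9. The step needs C- over O-alkylation and mono- over dialkylation: the O-benzhydryl enol ether and the symmetrical ether of 2 form reversibly and re-ionise under the acid, whereas the C–C bond does not under these mild conditions, so the material should collect in 4. A second alkylation at C2 would create a quaternary carbon bearing two diarylmethyl groups and is sterically excluded. Attack of the cation on an anisyl ring is outrun by the far more nucleophilic enol, which is used in excess.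

Step 3
Reactants: 4 2-[(4-methoxyphenyl)(phenyl)methyl]cyclohexane-1,3-dione
Product: 5 3-methoxy-2-[(4-methoxyphenyl)(phenyl)methyl]cyclohex-2-en-1-one (racemic)
Conditions: Me2SO4, K2CO3, acetone, reflux
Reagents that add atoms: dimethyl sulfate, COS(=O)(=O)OC
Why: O-alkylation of an enolised 2-substituted 1,3-dione with a hard methylating agent is standard; C-methylation would need a quaternary centre beside the diarylmethyl group. Both oxygens of 4 are equivalent, so only one vinylogous ester can form.

Step 4
Reactants: 5 3-methoxy-2-[(4-methoxyphenyl)(phenyl)methyl]cyclohex-2-en-1-one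
Product: 7 3-methoxy-2-[(4-methoxyphenyl)(phenyl)methyl]-6-methylcyclohex-2-en-1-one (racemic; mixture of diastereomers), via lithium enolate 6 (not isolated)
Conditions: LiN(i-Pr)2 (1.1 equiv), THF, −78 °C; MeI, −78 to 0 °C
Reagents that add atoms: iodomethane, CI
Why: Kinetic deprotonation of a 3-alkoxy-enone by a lithium amide occurs at the alpha-prime carbon C6 (Stork–Danheiser alkylation), and the enolate is methylated there; the doubly benzylic C7–H is far less acidic. The new centre at C6 is uncontrolled and becomes the aromatic C1.

Step 5
Reactants: 7 3-methoxy-2-[(4-methoxyphenyl)(phenyl)methyl]-6-methylcyclohex-2-en-1-one; 8 4-ethynylanisole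
Product: 11 3-[(4-methoxyphenyl)ethynyl]-2-[(4-methoxyphenyl)(phenyl)methyl]-4-methylcyclohex-2-en-1-one (racemic; mixture of diastereomers), via lithium acetylide 9 (not isolated), via propargylic carbinol 10 (not isolated)
Conditions: 8, n-BuLi, THF, −78 °C; add 7, −78 to 0 °C; then 1 M HCl, THF, rt
Reagents that add atoms: water, O
Why: Stork–Danheiser sequence: the slim acetylide adds 1,2 to the vinylogous ester carbonyl, and aqueous acid ionises the tertiary carbinol with help from the enol ether oxygen, water then attacking the methoxy-bearing carbon to give the transposed enone. The alkynyl group ends on the carbon next to the methyl-bearing carbon, as ring A requires.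

Step 6
Reactants: 11 3-[(4-methoxyphenyl)ethynyl]-2-[(4-methoxyphenyl)(phenyl)methyl]-4-methylcyclohex-2-en-1-one; 12 4-bromoanisole
Product: 15 1-(4-methoxyphenyl)-3-[(4-methoxyphenyl)ethynyl]-2-[(4-methoxyphenyl)(phenyl)methyl]-4-methylcyclohex-2-en-1-ol (racemic; mixture of diastereomers), via aryllithium 13 (not isolated), via arylcerium dichloride 14 (not isolated)
Conditions: 12, n-BuLi, THF, −78 °C; anhydrous CeCl3, THF, −78 °C; add 11, −78 to 0 °C; H2O
Reagents that add atoms: none
Why: Bromine–lithium exchange gives the aryllithium, and transmetallation to cerium gives a weakly basic, strongly oxophilic reagent that adds 1,2 to hindered enolisable enones in preference to enolisation or conjugate addition. The new carbinol centre is uncontrolled and is lost in step 7.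

Step 7
Reactants: 15 1-(4-methoxyphenyl)-3-[(4-methoxyphenyl)ethynyl]-2-[(4-methoxyphenyl)(phenyl)methyl]-4-methylcyclohex-2-en-1-ol
Product: 17 4'-methoxy-3-[(4-methoxyphenyl)ethynyl]-2-[(4-methoxyphenyl)(phenyl)methyl]-4-methyl-1,1'-biphenyl (racemic), via cyclohexadiene 16 (not isolated)
Conditions: TsOH·H2O (5 mol%), toluene, 40 °C; then DDQ (1.1 equiv), rt
Reagents that add atoms: none
Why: Acid ionises the tertiary allylic, benzylic alcohol to an anisyl-stabilised allyl cation that loses a ring proton (E1 dehydration) to give the cyclohexadiene, and DDQ dehydrogenation then aromatises ring A; a double-bond isomer of 16 would give the same arene. The ring hydrogens of a cyclohexadiene are removed much more readily than the shielded C7–H, so one equivalent of oxidant should stop at 17.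

Step 8
Reactants: 17 4'-methoxy-3-[(4-methoxyphenyl)ethynyl]-2-[(4-methoxyphenyl)(phenyl)methyl]-4-methyl-1,1'-biphenyl
Product: 18 2-[(4-hydroxyphenyl)(phenyl)methyl]-3-[(4-hydroxyphenyl)ethynyl]-4-methyl-[1,1'-biphenyl]-4'-ol (racemic)
Conditions: BBr3, CH2Cl2, −78 to 0 °C; H2O
Reagents that add atoms: none
Why: BBr3 cleavage of aryl methyl ethers, with hydrolysis of the aryl borates on work-up; the low temperature is chosen to keep the internal diarylalkyne from adding HBr, and the C7–H bond is inert to the Lewis acid.

Step 9
Reactants: 18 2-[(4-hydroxyphenyl)(phenyl)methyl]-3-[(4-hydroxyphenyl)ethynyl]-4-methyl-[1,1'-biphenyl]-4'-ol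
Product: 19 selaginellin A
Conditions: DDQ (1.0 equiv), 1,4-dioxane, rt
Reagents that add atoms: none
Why: Quinone dehydrogenation of a 4-(diarylmethyl)phenol to a fuchsone-type para-quinone methide: hydride leaves from C7, para to the hydroxyl of ring D, and the phenolic proton follows. Rings B and E have no benzylic hydrogen para to their hydroxyl groups and should not be dehydrogenated by one equivalent of oxidant; the C7 stereocentre disappears.

## Compound list

1 | 4-methoxybenzophenone | O=C(c1ccccc1)c1ccc(OC)cc1 | starting material
2 | (4-methoxyphenyl)(phenyl)methanol (racemic, one enantiomer drawn) | O[C@H](c1ccccc1)c1ccc(OC)cc1 | intermediate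
3 | cyclohexane-1,3-dione | O=C1CCCC(=O)C1 | starting material
4 | 2-[(4-methoxyphenyl)(phenyl)methyl]cyclohexane-1,3-dione (racemic, one enantiomer drawn) | O=C1CCCC(=O)C1[C@@H](c1ccccc1)c1ccc(OC)cc1 | intermediate
5 | 3-methoxy-2-[(4-methoxyphenyl)(phenyl)methyl]cyclohex-2-en-1-one (racemic, one enantiomer drawn) | COC1=C([C@@H](c2ccccc2)c2ccc(OC)cc2)C(=O)CCC1 | intermediate
6 | lithium 5-methoxy-6-[(4-methoxyphenyl)(phenyl)methyl]cyclohexa-1,5-dien-1-olate (racemic, one enantiomer drawn) | [Li]OC1=CCCC(OC)=C1[C@@H](c1ccccc1)c1ccc(OC)cc1 | intermediate (not isolated)
7 | 3-methoxy-2-[(4-methoxyphenyl)(phenyl)methyl]-6-methylcyclohex-2-en-1-one (racemic, mixture of diastereomers) | COC1=C(C(c2ccccc2)c2ccc(OC)cc2)C(=O)C(C)CC1 | intermediate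
8 | 4-ethynylanisole | C#Cc1ccc(OC)cc1 | starting material
9 | lithium (4-methoxyphenyl)acetylide | [Li]C#Cc1ccc(OC)cc1 | intermediate (not isolated)
10 | 3-methoxy-1-[(4-methoxyphenyl)ethynyl]-2-[(4-methoxyphenyl)(phenyl)methyl]-6-methylcyclohex-2-en-1-ol (racemic, mixture of diastereomers) | COC1=C(C(c2ccccc2)c2ccc(OC)cc2)C(O)(C#Cc2ccc(OC)cc2)C(C)CC1 | intermediate (not isolated)
11 | 3-[(4-methoxyphenyl)ethynyl]-2-[(4-methoxyphenyl)(phenyl)methyl]-4-methylcyclohex-2-en-1-one (racemic, mixture of diastereomers) | O=C1CCC(C)C(C#Cc2ccc(OC)cc2)=C1C(c1ccccc1)c1ccc(OC)cc1 | intermediate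
12 | 4-bromoanisole | COc1ccc(Br)cc1 | starting material
13 | 4-methoxyphenyllithium | [Li]c1ccc(OC)cc1 | intermediate (not isolated)
14 | dichloro(4-methoxyphenyl)cerium | COc1ccc([Ce](Cl)Cl)cc1 | intermediate (not isolated)
15 | 1-(4-methoxyphenyl)-3-[(4-methoxyphenyl)ethynyl]-2-[(4-methoxyphenyl)(phenyl)methyl]-4-methylcyclohex-2-en-1-ol (racemic, mixture of diastereomers) | COc1ccc(C2(O)CCC(C)C(C#Cc3ccc(OC)cc3)=C2C(c2ccccc2)c2ccc(OC)cc2)cc1 | intermediate
16 | 3-(4-methoxyphenyl)-1-[(4-methoxyphenyl)ethynyl]-2-[(4-methoxyphenyl)(phenyl)methyl]-6-methylcyclohexa-1,3-diene (racemic, mixture of diastereomers) | COc1ccc(C2=CCC(C)C(C#Cc3ccc(OC)cc3)=C2C(c2ccccc2)c2ccc(OC)cc2)cc1 | intermediate (not isolated)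
17 | 4'-methoxy-3-[(4-methoxyphenyl)ethynyl]-2-[(4-methoxyphenyl)(phenyl)methyl]-4-methyl-1,1'-biphenyl (racemic, one enantiomer drawn) | Cc1ccc(-c2ccc(OC)cc2)c([C@@H](c2ccccc2)c2ccc(OC)cc2)c1C#Cc1ccc(OC)cc1 | intermediate
18 | 2-[(4-hydroxyphenyl)(phenyl)methyl]-3-[(4-hydroxyphenyl)ethynyl]-4-methyl-[1,1'-biphenyl]-4'-ol (racemic, one enantiomer drawn) | Cc1ccc(-c2ccc(O)cc2)c([C@@H](c2ccccc2)c2ccc(O)cc2)c1C#Cc1ccc(O)cc1 | intermediate
19 | selaginellin A, 4-[{4'-hydroxy-3-[(4-hydroxyphenyl)ethynyl]-4-methyl-[1,1'-biphenyl]-2-yl}(phenyl)methylidene]cyclohexa-2,5-dien-1-one | Cc1ccc(-c2ccc(O)cc2)c(C(=C2C=CC(=O)C=C2)c2ccccc2)c1C#Cc1ccc(O)cc1 | target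

## Step count and least certain steps

Total step count: 9. Longest linear sequence: 9 steps (1, 2, 4, 5, 7, 11, 15, 17, 18, 19); compounds 3, 8 and 12 are commercial and enter directly.

Step 2 (key step). The most likely failure is loss of material through reversible side equilibria. These are self-etherification of 2, O-alkylation of the enol that is slow to revert, Friedel–Crafts attack of the cation on the anisyl ring of a second molecule, and acid-induced self-condensation of 3. All stem from generating a long-lived cation under acid in the presence of several nucleophiles.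

The fallback keeps the same bond but uses a carbanion under basic conditions, so nothing is reversible and no oxygen nucleophile competes. Setting out from 2, dry HCl in CH2Cl2 should give 1-[chloro(phenyl)methyl]-4-methoxybenzene F1. Commercial 1,5-dimethoxycyclohexa-1,4-diene, the bis(methyl enol ether) of 3, is deprotonated by t-BuLi in THF at −78 °C at the carbon between the two methoxy-bearing carbons to give (2,6-dimethoxycyclohexa-2,5-dien-1-yl)lithium F2. Alkylation of this anion with F1 should give 1,5-dimethoxy-6-[(4-methoxyphenyl)(phenyl)methyl]cyclohexa-1,4-diene F3, and dilute aqueous HCl in THF hydrolyses both enol ethers, returning to the route at 4.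

Step 5. The acetylide may fail to add, because the carbonyl of 7 is deactivated as a vinylogous ester and is shielded by the diarylmethyl group on one side and the methyl-bearing carbon on the other; deprotonation would then return 7.

The fallback reverses the order in which the two carbonyl carbons receive their nucleophiles, so that the acetylide meets a true ketone. Setting out from 5, addition of aryllithium 13 should give 3-methoxy-1-(4-methoxyphenyl)-2-[(4-methoxyphenyl)(phenyl)methyl]cyclohex-2-en-1-ol F4, which aqueous HCl transposes to 3-(4-methoxyphenyl)-2-[(4-methoxyphenyl)(phenyl)methyl]cyclohex-2-en-1-one F5. Kinetic deprotonation with LiN(i-Pr)2 at −78 °C gives lithium 5-(4-methoxyphenyl)-6-[(4-methoxyphenyl)(phenyl)methyl]cyclohexa-1,5-dien-1-olate F6, and iodomethane converts it into 3-(4-methoxyphenyl)-2-[(4-methoxyphenyl)(phenyl)methyl]-6-methylcyclohex-2-en-1-one F7. Acetylide 9 then adds to the ketone to give 3-(4-methoxyphenyl)-1-[(4-methoxyphenyl)ethynyl]-2-[(4-methoxyphenyl)(phenyl)methyl]-6-methylcyclohex-2-en-1-ol F8. Acid dehydration of F8 towards the methylene next to the anisyl-bearing carbon comes back to the route at 16, which is aromatised to 17 as in step 7; a double-bond isomer would converge on 17 as well.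

Step 6. Enolisation at the methylene beside the carbonyl, or addition across the conjugated enyne, may compete with attack at a carbonyl that is shielded by the neighbouring diarylmethyl group.

The fallback makes the C4–ring B bond by cross-coupling and turns the competing enolisation into the productive step. Setting out from 11, KN(SiMe3)2 in THF at −78 °C should give potassium 5-[(4-methoxyphenyl)ethynyl]-6-[(4-methoxyphenyl)(phenyl)methyl]-4-methylcyclohexa-1,5-dien-1-olate F9. Trapping with N-phenylbis(trifluoromethanesulfonimide) gives 5-[(4-methoxyphenyl)ethynyl]-6-[(4-methoxyphenyl)(phenyl)methyl]-4-methylcyclohexa-1,5-dien-1-yl trifluoromethanesulfonate F10. Suzuki coupling of F10 with 4-methoxyphenylboronic acid (Pd(PPh3)4, K3PO4, dioxane/H2O, 80 °C) comes back to the route at 16, which DDQ aromatises to 17.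

Step 9. The oxidation may not stay at C7: the C7–H bond is shielded by two ortho substituents, so hydride loss may be slow, and the oxidant may instead attack the two other free phenols by oxidative coupling or over-oxidise the electron-rich product.

The fallback moves the oxidation of C7 ahead of the demethylation, so that no free phenol is present when the oxidant is used. Setting out from 17, excess DDQ in MeCN/H2O at 60 °C should remove hydride from C7 and water should capture the cation, giving {4'-methoxy-3-[(4-methoxyphenyl)ethynyl]-4-methyl-[1,1'-biphenyl]-2-yl}(4-methoxyphenyl)(phenyl)methanol F11. BBr3 in CH2Cl2 then cleaves the three methyl ethers and ionises the carbinol, and aqueous work-up delivers the quinone methide, returning to the route at 19 without passing through 18.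

## Further compounds

F1 | step 2 | 1-[chloro(phenyl)methyl]-4-methoxybenzene (racemic, one enantiomer drawn) | Cl[C@H](c1ccccc1)c1ccc(OC)cc1
F2 | step 2 | (2,6-dimethoxycyclohexa-2,5-dien-1-yl)lithium | [Li]C1C(OC)=CCC=C1OC
F3 | step 2 | 1,5-dimethoxy-6-[(4-methoxyphenyl)(phenyl)methyl]cyclohexa-1,4-diene (racemic, one enantiomer drawn) | COC1=CCC=C(OC)C1[C@@H](c1ccccc1)c1ccc(OC)cc1
F4 | step 5 | 3-methoxy-1-(4-methoxyphenyl)-2-[(4-methoxyphenyl)(phenyl)methyl]cyclohex-2-en-1-ol (racemic, mixture of diastereomers) | COC1=C(C(c2ccccc2)c2ccc(OC)cc2)C(O)(c2ccc(OC)cc2)CCC1
F5 | step 5 | 3-(4-methoxyphenyl)-2-[(4-methoxyphenyl)(phenyl)methyl]cyclohex-2-en-1-one (racemic, one enantiomer drawn) | COc1ccc(C2=C([C@@H](c3ccccc3)c3ccc(OC)cc3)C(=O)CCC2)cc1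
F6 | step 5 | lithium 5-(4-methoxyphenyl)-6-[(4-methoxyphenyl)(phenyl)methyl]cyclohexa-1,5-dien-1-olate (racemic, one enantiomer drawn) | [Li]OC1=CCCC(c2ccc(OC)cc2)=C1[C@@H](c1ccccc1)c1ccc(OC)cc1
F7 | step 5 | 3-(4-methoxyphenyl)-2-[(4-methoxyphenyl)(phenyl)methyl]-6-methylcyclohex-2-en-1-one (racemic, mixture of diastereomers) | COc1ccc(C2=C(C(c3ccccc3)c3ccc(OC)cc3)C(=O)C(C)CC2)cc1
F8 | step 5 | 3-(4-methoxyphenyl)-1-[(4-methoxyphenyl)ethynyl]-2-[(4-methoxyphenyl)(phenyl)methyl]-6-methylcyclohex-2-en-1-ol (racemic, mixture of diastereomers) | COc1ccc(C#CC2(O)C(C)CCC(c3ccc(OC)cc3)=C2C(c2ccccc2)c2ccc(OC)cc2)cc1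
F9 | step 6 | potassium 5-[(4-methoxyphenyl)ethynyl]-6-[(4-methoxyphenyl)(phenyl)methyl]-4-methylcyclohexa-1,5-dien-1-olate (racemic, mixture of diastereomers) | [K]OC1=CCC(C)C(C#Cc2ccc(OC)cc2)=C1C(c1ccccc1)c1ccc(OC)cc1
F10 | step 6 | 5-[(4-methoxyphenyl)ethynyl]-6-[(4-methoxyphenyl)(phenyl)methyl]-4-methylcyclohexa-1,5-dien-1-yl trifluoromethanesulfonate (racemic, mixture of diastereomers) | CC1CC=C(OS(=O)(=O)C(F)(F)F)C(C(c2ccccc2)c2ccc(OC)cc2)=C1C#Cc1ccc(OC)cc1
F11 | step 9 | {4'-methoxy-3-[(4-methoxyphenyl)ethynyl]-4-methyl-[1,1'-biphenyl]-2-yl}(4-methoxyphenyl)(phenyl)methanol (racemic, one enantiomer drawn) | Cc1ccc(-c2ccc(OC)cc2)c([C@](O)(c2ccccc2)c2ccc(OC)cc2)c1C#Cc1ccc(OC)cc1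
A1 | alternative 1 | cis-3-methyl-6-(4-methoxyphenyl)-2-[(4-methoxyphenyl)ethynyl]cyclohexa-1,4-dien-1-yl phenyl ketone (racemic, one enantiomer drawn) | C[C@H]1C=C[C@@H](c2ccc(OC)cc2)C(C(=O)c2ccccc2)=C1C#Cc1ccc(OC)cc1
A2 | alternative 1 | (1E,3E)-1-(4-methoxyphenyl)penta-1,3-diene | C/C=C/C=C/c1ccc(OC)cc1
A3 | alternative 1 | 5-(4-methoxyphenyl)-1-phenylpenta-2,4-diyn-1-one | O=C(c1ccccc1)C#CC#Cc1ccc(OC)cc1
A4 | alternative 2 | 2-bromo-4'-methoxy-3-[(4-methoxyphenyl)ethynyl]-4-methyl-1,1'-biphenyl | Cc1ccc(-c2ccc(OC)cc2)c(Br)c1C#Cc1ccc(OC)cc1
A5 | alternative 2 | (Z)-2-bromo-3-[2-bromo-1-(4-methoxyphenyl)ethenyl]-4'-methoxy-4-methyl-1,1'-biphenyl | Cc1ccc(-c2ccc(OC)cc2)c(Br)c1/C(=C\Br)c1ccc(OC)cc1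
A6 | alternative 3 | [6-chloro-2-[(4-methoxyphenyl)ethynyl]-3-methylphenyl](phenyl)methanone | Cc1ccc(Cl)c(C(=O)c2ccccc2)c1C#Cc1ccc(OC)cc1
A7 | alternative 3 | 4-chloro-2-iodotoluene | Cc1ccc(Cl)cc1I
A8 | alternative 3 | benzoic anhydride | O=C(OC(=O)c1ccccc1)c1ccccc1
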